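## Retrosynthetic overview

1. The vinyl group on the quaternary carbon comes from Zweifel olefination of a tertiary allylic pinacol boronate (36).
2. Key bond C(quaternary)–CH2: lithiation–borylation of the α-lithiated (S)-allylic carbamate 33 with the primary boronate 10. The carbinol carbon acts as a nucleophile and the 1,2-metallate shift sets the quaternary centre stereospecifically.
3. Boronate 10 comes from 3,4-dimethylanisole: Birch reduction, asymmetric enone isomerisation, cuprate addition with borylmethyl trapping, methylenation, Matteson homologation.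
4. Carbamate 33 comes from an HWE/CBS sequence on aldehyde 29. The chain is built by two Ni-catalysed alkyl–alkyl Negishi couplings (the second with a zinc homoenolate); both earlier pieces derive from desymmetrised meso-2,3-dimethylsuccinic anhydride.
5. Rings: the only carbocycle is present from step 1 (arene to cyclohexenone); a γ-lactone (15) appears only transiently in the chain synthesis.

Assumption: in steps 2 and 7 the cinchona catalyst of the pseudoenantiomeric series that delivers the drawn enantiomer is used (if step 7 gave the other hemiester, reducing its ester instead of its acid leads to the same lactone 15).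

## Route

Step 1
Reactants: 1 3,4-dimethylanisole
Product: 3 3,4-dimethylcyclohex-3-en-1-one, via Birch diene 2 (not isolated)
Conditions: Li, NH3(l), t-BuOH, THF, −78 to −33 °C; then (CO2H)2, MeOH/H2O, rt
Reagents that add atoms: water, O
Why: Birch reduction leaves the two double bonds on the methoxy- and methyl-bearing carbons, and mild enol-ether hydrolysis stops at the unconjugated β,γ-enone.

Step 2
Reactants: 3 3,4-dimethylcyclohex-3-en-1-one
Product: 4 (S)-3,4-dimethylcyclohex-2-en-1-one
Conditions: 9-amino-9-deoxy-epi-cinchona primary-amine catalyst (10 mol %), ArCO2H (20 mol %), toluene, −25 °C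
Reagents that add atoms: none
Why: Amine-catalysed enantioselective olefin isomerisation (dienamine formation, then face-selective γ-protonation by the chiral ammonium) gives the conjugated enone and sets C4 as (S).

Step 3
Reactants: 4 (S)-3,4-dimethylcyclohex-2-en-1-one; 5 2-(iodomethyl)-4,4,5,5-tetramethyl-1,3,2-dioxaborolane
Product: 7 (2R,4S)-3,3,4-trimethyl-2-[(4,4,5,5-tetramethyl-1,3,2-dioxaborolan-2-yl)methyl]cyclohexan-1-one, via lithium enolate 6 (not isolated)
Conditions: Me2CuLi (1.3 equiv), Et2O, −20 °C; then 5 (1.5 equiv), THF/HMPA, −78 to 0 °C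
Reagents that add atoms: lithium dimethylcuprate, [Li+].C[Cu-]C
Why: Cuprate 1,4-addition builds the gem-dimethyl carbon and a regiodefined enolate, which is C-alkylated by the iodomethylboronate (enolate alkylation through a boron ate complex) axially and anti to the pseudo-axial C3 methyl of the half-chair that keeps the C4 methyl equatorial, giving the 2,4-trans ketone.

Step 4
Reactants: 7 (2R,4S)-3,3,4-trimethyl-2-[(4,4,5,5-tetramethyl-1,3,2-dioxaborolan-2-yl)methyl]cyclohexan-1-one
Product: 8 2-{[(1S,3S)-2,2,3-trimethyl-6-methylidenecyclohexyl]methyl}-4,4,5,5-tetramethyl-1,3,2-dioxaborolane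
Conditions: Cp2TiMe2 (2 equiv), toluene/THF, 65 °C, dark
Reagents that add atoms: dimethyltitanocene (Petasis reagent), [CH3-].[CH3-].[Ti+4].[cH-]1cccc1.[cH-]1cccc1
Why: Petasis methylenation (Cp2Ti=CH2) is non-basic, so the epimerisable α-centre keeps its trans configuration and the boronic ester is untouched.

Step 5
Reactants: 8 2-{[(1S,3S)-2,2,3-trimethyl-6-methylidenecyclohexyl]methyl}-4,4,5,5-tetramethyl-1,3,2-dioxaborolane
Product: 10 2-{2-[(1S,3S)-2,2,3-trimethyl-6-methylidenecyclohexyl]ethyl}-4,4,5,5-tetramethyl-1,3,2-dioxaborolane, via boron ate complex 9 (not isolated)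
Conditions: ClCH2I (2 equiv), n-BuLi (1.5 equiv), THF, −78 °C to rt
Reagents that add atoms: chloroiodomethane (source of LiCH2Cl), ClCI
Why: Matteson homologation: LiCH2Cl adds to boron and the primary alkyl group migrates with loss of chloride, inserting the second CH2 of the linker without touching a stereocentre.

Step 6
Reactants: 11 meso-2,3-dimethylsuccinic acid
Product: 12 cis-3,4-dimethyloxolane-2,5-dione (meso anhydride)
Conditions: AcCl, reflux; evaporate
Reagents that add atoms: none
Why: Dehydrative cyclisation via the mixed anhydride gives the cyclic anhydride with the cis (meso) arrangement retained.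

Step 7
Reactants: 12 cis-3,4-dimethyloxolane-2,5-dione
Product: 13 (2R,3S)-4-methoxy-2,3-dimethyl-4-oxobutanoic acid
Conditions: MeOH (10 equiv), (DHQD)2AQN-type cinchona catalyst (10 mol %), Et2O, −30 °C
Reagents that add atoms: methanol, CO
Why: Alkaloid-catalysed desymmetrising methanolysis of the meso anhydride differentiates the enantiotopic carbonyls and so fixes both methyl-bearing centres at once.

Step 8
Reactants: 13 (2R,3S)-4-methoxy-2,3-dimethyl-4-oxobutanoic acid
Product: 15 (3S,4R)-3,4-dimethyloxolan-2-one, via hydroxy ester 14 (not isolated)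
Conditions: BH3·SMe2, THF, −10 °C to rt; MeOH quench; then p-TsOH (cat.), CH2Cl2, rt
Reagents that add atoms: none
Why: Borane reduces the carboxylic acid chemoselectively beside the ester, and the γ-hydroxy ester lactonises under acid without touching either stereocentre.

Step 9
Reactants: 15 (3S,4R)-3,4-dimethyloxolan-2-one
Product: 18 methyl (2S,3R)-4-iodo-2,3-dimethylbutanoate, via silyl ester 16 (not isolated), via iodo acid 17 (not isolated)
Conditions: Me3SiI (1.3 equiv), CH2Cl2, rt; then MeOH, 40 °C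
Reagents that add atoms: iodotrimethylsilane, C[Si](C)(C)I; methanol, CO
Why: Silyl-activated SN2 dealkylation of the lactone by iodide at the CH2–O carbon, then acid-catalysed methanolysis and Fischer esterification, opens the ring away from both stereocentres.

Step 10
Reactants: 18 methyl (2S,3R)-4-iodo-2,3-dimethylbutanoate
Product: 19 methyl (S)-2,3-dimethylbutanoate
Conditions: Bu3SnH, AIBN (cat.), benzene, 80 °C
Reagents that add atoms: none
Why: Radical hydrodeiodination (tin hydride chain) turns CH2I into the second methyl of the isopropyl group; the radical is not at the remaining stereocentre.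

Step 11
Reactants: 19 methyl (S)-2,3-dimethylbutanoate
Product: 20 (S)-2,3-dimethylbutan-1-ol
Conditions: LiAlH4, Et2O, 0 °C
Reagents that add atoms: none
Why: Hydride reduction of the ester to the primary alcohol, with no epimerisation of the α-centre.

Step 12
Reactants: 20 (S)-2,3-dimethylbutan-1-ol
Product: 21 (S)-1-iodo-2,3-dimethylbutane
Conditions: I2, PPh3, imidazole, CH2Cl2, 0 °C to rt
Reagents that add atoms: iodine, II
Why: Appel-type iodination proceeds by SN2 at the primary carbon only.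

Step 13
Reactants: 21 (S)-1-iodo-2,3-dimethylbutane; 18 methyl (2S,3R)-4-iodo-2,3-dimethylbutanoate
Product: 23 methyl (2S,3S,6R)-2,3,6,7-tetramethyloctanoate, via alkylzinc iodide 22 (not isolated)
Conditions: 21, Zn dust (activated), THF, 40 °C; then 18, Ni(acac)2 (10 mol %), 4-fluorostyrene (20 mol %), Bu4NI, THF/NMP, −5 °C to rt
Reagents that add atoms: none
Why: Zinc insertion followed by Ni-catalysed alkyl–alkyl Negishi coupling joins two primary sp3 carbons, tolerates the ester, and no stereocentre sits on a reacting carbon.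

Step 14
Reactants: 23 methyl (2S,3S,6R)-2,3,6,7-tetramethyloctanoate
Product: 24 (2S,3S,6R)-2,3,6,7-tetramethyloctan-1-ol
Conditions: LiAlH4, Et2O, 0 °C
Reagents that add atoms: none
Why: Hydride reduction of the ester to the primary alcohol.

Step 15
Reactants: 24 (2S,3S,6R)-2,3,6,7-tetramethyloctan-1-ol
Product: 25 (2S,3S,6R)-1-iodo-2,3,6,7-tetramethyloctane
Conditions: I2, PPh3, imidazole, CH2Cl2, 0 °C to rt
Reagents that add atoms: iodine, II
Why: Appel-type iodination at the primary carbon.

Step 16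
Reactants: 25 (2S,3S,6R)-1-iodo-2,3,6,7-tetramethyloctane; 26 methyl (S)-3-bromo-2-methylpropanoate
Product: 28 methyl (2R,5R,6S,9R)-2,5,6,9,10-pentamethylundecanoate, via zinc homoenolate 27 (not isolated)
Conditions: 26, Zn dust, LiCl, THF, 50 °C; then 25, Ni(acac)2 (10 mol %), 4-fluorostyrene (20 mol %), Bu4NI, THF/NMP, −5 °C to rt
Reagents that add atoms: none
Why: The β-zincio ester (a zinc homoenolate, nucleophilic at the carbon β to the ester) undergoes Ni-catalysed alkyl–alkyl Negishi coupling; its stereocentre is not the metallated carbon and is carried through unchanged.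

Step 17
Reactants: 28 methyl (2R,5R,6S,9R)-2,5,6,9,10-pentamethylundecanoate
Product: 29 (2R,5R,6S,9R)-2,5,6,9,10-pentamethylundecanal
Conditions: DIBAL-H (1.1 equiv), CH2Cl2, −78 °C; Rochelle salt
Reagents that add atoms: none
Why: DIBAL half-reduction stops at the tetrahedral aluminium hemiacetal at −78 °C and releases the aldehyde on work-up.

Step 18
Reactants: 29 (2R,5R,6S,9R)-2,5,6,9,10-pentamethylundecanal; 30 dimethyl (2-oxopropyl)phosphonate
Product: 31 (3E,5R,8R,9S,12R)-5,8,9,12,13-pentamethyltetradec-3-en-2-one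
Conditions: 30, Ba(OH)2 (activated), THF; then 29, THF/H2O 40:1, rt
Reagents that add atoms: none
Why: Horner–Wadsworth–Emmons olefination under mild Ba(OH)2 conditions gives the E-enone without epimerising the α-methyl aldehyde.

Step 19
Reactants: 31 (3E,5R,8R,9S,12R)-5,8,9,12,13-pentamethyltetradec-3-en-2-one
Product: 32 (2S,3E,5R,8R,9S,12R)-5,8,9,12,13-pentamethyltetradec-3-en-2-ol
Conditions: (R)-Me-CBS (20 mol %), catecholborane (1.8 equiv), toluene, −78 °C
Reagents that add atoms: none
Why: Corey–Bakshi–Shibata reduction: the (R)-oxazaborolidine delivers hydride to the ketone face that gives the (S)-allylic alcohol (alkenyl as the large group), with 1,2-selectivity.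

Step 20
Reactants: 32 (2S,3E,5R,8R,9S,12R)-5,8,9,12,13-pentamethyltetradec-3-en-2-ol
Product: 33 (2S,3E,5R,8R,9S,12R)-5,8,9,12,13-pentamethyltetradec-3-en-2-yl N,N-diisopropylcarbamate
Conditions: iPr2NCOCl, Et3N, CH2Cl2, reflux
Reagents that add atoms: N,N-diisopropylcarbamoyl chloride, CC(C)N(C(C)C)C(Cl)=O
Why: O-Carbamoylation (acyl substitution at the carbamoyl chloride) installs the Hoppe directing and leaving group with retention at the carbinol carbon.

Step 21
Reactants: 33 (2S,3E,5R,8R,9S,12R)-5,8,9,12,13-pentamethyltetradec-3-en-2-yl N,N-diisopropylcarbamate; 10 2-{2-[(1S,3S)-2,2,3-trimethyl-6-methylidenecyclohexyl]ethyl}-4,4,5,5-tetramethyl-1,3,2-dioxaborolane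
Product: 36 2-{(3S,4E,6R,9R,10S,13R)-3,6,9,10,13,14-hexamethyl-1-[(1S,3S)-2,2,3-trimethyl-6-methylidenecyclohexyl]pentadec-4-en-3-yl}-4,4,5,5-tetramethyl-1,3,2-dioxaborolane, via lithiated carbamate 34 (not isolated), via boron ate complex 35 (not isolated)
Conditions: s-BuLi (1.1 equiv), TMEDA, Et2O, −78 °C; then 10 (1.2 equiv), −78 °C, 1 h; then −78 °C to rt, 16 h
Reagents that add atoms: none
Why: Hoppe–Aggarwal lithiation–borylation: deprotonation with retention gives a configurationally stable α-oxy allyl-lithium, a reversed-polarity (d1, homoenolate-class) synthon whose carbinol carbon, normally the electrophilic end of an allylic ester, attacks the boron of 10 at the α-position with retention; the anti-periplanar 1,2-metallate shift of the primary alkyl group with loss of carbamate (inversion) then joins two formally nucleophilic carbons (C–Li and C–B), forms the quaternary centre as (S) and keeps the E-alkene.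

Step 22
Reactants: 36 2-{(3S,4E,6R,9R,10S,13R)-3,6,9,10,13,14-hexamethyl-1-[(1S,3S)-2,2,3-trimethyl-6-methylidenecyclohexyl]pentadec-4-en-3-yl}-4,4,5,5-tetramethyl-1,3,2-dioxaborolane
Product: 39 (3S,4E,6R,9R,10S,13R)-3,6,9,10,13,14-hexamethyl-3-{2-[(1S,3S)-2,2,3-trimethyl-6-methylidenecyclohexyl]ethyl}pentadeca-1,4-diene, via vinyl ate complex 37 (not isolated), via iodo boronate 38 (not isolated)
Conditions: CH2=CHLi (4 equiv, from Sn(CH=CH2)4 + n-BuLi), THF, −78 °C to rt; I2, MeOH, −78 °C; NaOMe, MeOH, −78 °C to rt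
Reagents that add atoms: tetravinylstannane (source of vinyllithium, [Li]C=C), C=C[Sn](C=C)(C=C)C=C
Why: Zweifel olefination: vinyllithium forms the vinyl boronate, iodine triggers 1,2-migration of the tertiary allylic group with retention, and methoxide-induced anti-elimination of boron and iodide leaves the vinyl group on the quaternary carbon without touching the other alkenes.

## Compound list

1 | 3,4-dimethylanisole | COc1ccc(C)c(C)c1 | starting material
2 | 1-methoxy-4,5-dimethylcyclohexa-1,4-diene | COC1=CCC(C)=C(C)C1 | intermediate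
3 | 3,4-dimethylcyclohex-3-en-1-one | O=C1CCC(C)=C(C)C1 | intermediate
4 | (S)-3,4-dimethylcyclohex-2-en-1-one | O=C1C=C(C)[C@@H](C)CC1 | intermediate
5 | 2-(iodomethyl)-4,4,5,5-tetramethyl-1,3,2-dioxaborolane | CC1(C)OB(CI)OC1(C)C | starting material
6 | lithium (S)-3,3,4-trimethylcyclohex-1-en-1-olate | [Li+].[O-]C1=CC(C)(C)[C@@H](C)CC1 | intermediate
7 | (2R,4S)-3,3,4-trimethyl-2-[(4,4,5,5-tetramethyl-1,3,2-dioxaborolan-2-yl)methyl]cyclohexan-1-one (2,4-trans) | CC1(C)OB(C[C@H]2C(=O)CC[C@H](C)C2(C)C)OC1(C)C | intermediate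
8 | 2-{[(1S,3S)-2,2,3-trimethyl-6-methylidenecyclohexyl]methyl}-4,4,5,5-tetramethyl-1,3,2-dioxaborolane | CC1(C)OB(C[C@H]2C(=C)CC[C@H](C)C2(C)C)OC1(C)C | intermediate
9 | lithium (chloromethyl) ate complex of 8 | [Li+].ClC[B-]1(C[C@H]2C(=C)CC[C@H](C)C2(C)C)OC(C)(C)C(C)(C)O1 | intermediate
10 | 2-{2-[(1S,3S)-2,2,3-trimethyl-6-methylidenecyclohexyl]ethyl}-4,4,5,5-tetramethyl-1,3,2-dioxaborolane | CC1(C)OB(CC[C@H]2C(=C)CC[C@H](C)C2(C)C)OC1(C)C | intermediate
11 | meso-2,3-dimethylsuccinic acid ((2R,3S)-2,3-dimethylbutanedioic acid) | OC(=O)[C@@H](C)[C@@H](C)C(=O)O | starting material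
12 | cis-3,4-dimethyloxolane-2,5-dione (meso anhydride) | O=C1[C@@H](C)[C@@H](C)C(=O)O1 | intermediate
13 | (2R,3S)-4-methoxy-2,3-dimethyl-4-oxobutanoic acid | COC(=O)[C@@H](C)[C@@H](C)C(=O)O | intermediate
14 | methyl (2S,3R)-4-hydroxy-2,3-dimethylbutanoate | COC(=O)[C@@H](C)[C@@H](C)CO | intermediate
15 | (3S,4R)-3,4-dimethyloxolan-2-one (cis lactone) | O=C1[C@@H](C)[C@@H](C)CO1 | intermediate
16 | trimethylsilyl (2S,3R)-4-iodo-2,3-dimethylbutanoate | C[Si](C)(C)OC(=O)[C@@H](C)[C@@H](C)CI | intermediate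
17 | (2S,3R)-4-iodo-2,3-dimethylbutanoic acid | OC(=O)[C@@H](C)[C@@H](C)CI | intermediate
18 | methyl (2S,3R)-4-iodo-2,3-dimethylbutanoate | COC(=O)[C@@H](C)[C@@H](C)CI | intermediate
19 | methyl (S)-2,3-dimethylbutanoate | COC(=O)[C@@H](C)C(C)C | intermediate
20 | (S)-2,3-dimethylbutan-1-ol | OC[C@@H](C)C(C)C | intermediate
21 | (S)-1-iodo-2,3-dimethylbutane | IC[C@@H](C)C(C)C | intermediate
22 | [(S)-2,3-dimethylbutyl]zinc iodide | I[Zn]C[C@@H](C)C(C)C | intermediate
23 | methyl (2S,3S,6R)-2,3,6,7-tetramethyloctanoate | COC(=O)[C@@H](C)[C@@H](C)CC[C@@H](C)C(C)C | intermediate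
24 | (2S,3S,6R)-2,3,6,7-tetramethyloctan-1-ol | OC[C@@H](C)[C@@H](C)CC[C@@H](C)C(C)C | intermediate
25 | (2S,3S,6R)-1-iodo-2,3,6,7-tetramethyloctane | IC[C@@H](C)[C@@H](C)CC[C@@H](C)C(C)C | intermediate
26 | methyl (S)-3-bromo-2-methylpropanoate | COC(=O)[C@H](C)CBr | starting material
27 | [(S)-3-methoxy-2-methyl-3-oxopropyl]zinc bromide (zinc homoenolate) | COC(=O)[C@H](C)C[Zn]Br | intermediate
28 | methyl (2R,5R,6S,9R)-2,5,6,9,10-pentamethylundecanoate | COC(=O)[C@H](C)CC[C@@H](C)[C@@H](C)CC[C@@H](C)C(C)C | intermediate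
29 | (2R,5R,6S,9R)-2,5,6,9,10-pentamethylundecanal | O=C[C@H](C)CC[C@@H](C)[C@@H](C)CC[C@@H](C)C(C)C | intermediate
30 | dimethyl (2-oxopropyl)phosphonate | COP(=O)(CC(C)=O)OC | starting material
31 | (3E,5R,8R,9S,12R)-5,8,9,12,13-pentamethyltetradec-3-en-2-one | CC(=O)/C=C/[C@H](C)CC[C@@H](C)[C@@H](C)CC[C@@H](C)C(C)C | intermediate
32 | (2S,3E,5R,8R,9S,12R)-5,8,9,12,13-pentamethyltetradec-3-en-2-ol | C[C@H](O)/C=C/[C@H](C)CC[C@@H](C)[C@@H](C)CC[C@@H](C)C(C)C | intermediate
33 | (2S,3E,5R,8R,9S,12R)-5,8,9,12,13-pentamethyltetradec-3-en-2-yl N,N-diisopropylcarbamate | C[C@H](OC(=O)N(C(C)C)C(C)C)/C=C/[C@H](C)CC[C@@H](C)[C@@H](C)CC[C@@H](C)C(C)C | intermediate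
34 | α-lithiated carbamate (Li in place of the carbinol H of 33, retention) | C[C@]([Li])(OC(=O)N(C(C)C)C(C)C)/C=C/[C@H](C)CC[C@@H](C)[C@@H](C)CC[C@@H](C)C(C)C | intermediate
35 | lithium boron ate complex (carbinol carbon of 34 bound to the boron of 10) | [Li+].C[C@]([B-]1(CC[C@H]2C(=C)CC[C@H](C)C2(C)C)OC(C)(C)C(C)(C)O1)(OC(=O)N(C(C)C)C(C)C)/C=C/[C@H](C)CC[C@@H](C)[C@@H](C)CC[C@@H](C)C(C)C | intermediate
36 | 2-{(3S,4E,6R,9R,10S,13R)-3,6,9,10,13,14-hexamethyl-1-[(1S,3S)-2,2,3-trimethyl-6-methylidenecyclohexyl]pentadec-4-en-3-yl}-4,4,5,5-tetramethyl-1,3,2-dioxaborolane | CC1(C)OB(OC1(C)C)[C@@](C)(/C=C/[C@H](C)CC[C@@H](C)[C@@H](C)CC[C@@H](C)C(C)C)CC[C@H]2C(=C)CC[C@H](C)C2(C)C | intermediate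
37 | lithium vinyl ate complex of 36 | [Li+].C=C[B-]1(OC(C)(C)C(C)(C)O1)[C@@](C)(/C=C/[C@H](C)CC[C@@H](C)[C@@H](C)CC[C@@H](C)C(C)C)CC[C@H]2C(=C)CC[C@H](C)C2(C)C | intermediate
38 | β-iodoalkyl boronate after 1,2-shift (ICH2–CH(Bpin)– on the quaternary carbon; epimers at the boron-bearing carbon) | ICC(B1OC(C)(C)C(C)(C)O1)[C@@](C)(/C=C/[C@H](C)CC[C@@H](C)[C@@H](C)CC[C@@H](C)C(C)C)CC[C@H]2C(=C)CC[C@H](C)C2(C)C | intermediate
39 | (3S,4E,6R,9R,10S,13R)-3,6,9,10,13,14-hexamethyl-3-{2-[(1S,3S)-2,2,3-trimethyl-6-methylidenecyclohexyl]ethyl}pentadeca-1,4-diene (CNP0132765.1) | C=C[C@@](C)(/C=C/[C@H](C)CC[C@@H](C)[C@@H](C)CC[C@@H](C)C(C)C)CC[C@H]1C(=C)CC[C@H](C)C1(C)C | target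

## Step count and risks

Total step count: 22. Longest linear sequence: 17 steps (11 to 39, steps 6–22); the ring branch 1 to 10 is 5 steps.

**Step 3** (cuprate addition with borylmethyl trapping). The hindered copper/lithium enolate may be captured slowly or at oxygen by the iodomethylboronate, and the 2,4-trans ratio may erode by proton transfer. The fallback sets out from 4 and comes back at 10, using a two-carbon α-halo ester electrophile and a late borylation. The enolate from 4 and Me2CuLi is alkylated with methyl iodoacetate in THF/HMPA to give methyl 2-[(1R,3S)-2,2,3-trimethyl-6-oxocyclohexyl]acetate F1. Petasis methylenation of the ketone (faster than the ester) gives methyl 2-[(1S,3S)-2,2,3-trimethyl-6-methylidenecyclohexyl]acetate F2. LiAlH4 gives 2-[(1S,3S)-2,2,3-trimethyl-6-methylidenecyclohexyl]ethan-1-ol F3, and I2/PPh3/imidazole gives (1S,3S)-1-(2-iodoethyl)-2,2,3-trimethyl-6-methylidenecyclohexane F4. Copper-catalysed borylation (B2pin2, CuI, PPh3, LiOMe, DMF) then gives 10.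

**Step 16** (alkyl–alkyl Negishi coupling of the zinc homoenolate). Oxidative addition of the β-branched iodide may be slow and β-hydride elimination may compete. The fallback sets out from 23 and comes back at 29, replacing the sp3–sp3 coupling by an olefination. DIBAL-H reduction of 23 at −78 °C gives (2S,3S,6R)-2,3,6,7-tetramethyloctanal F5. A Wittig reaction with the ylide from commercial (S)-(3-hydroxy-2-methylpropyl)triphenylphosphonium bromide (2 equiv NaHMDS, THF, −78 °C) gives (2R,3Z,5S,6S,9R)-2,5,6,9,10-pentamethylundec-3-en-1-ol F6. Diimide reduction (TsNHNH2, NaOAc), chosen so that the two allylic stereocentres are not scrambled by alkene migration, gives (2R,5R,6S,9R)-2,5,6,9,10-pentamethylundecan-1-ol F7. Dess–Martin oxidation gives 29.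

**Step 21** (lithiation–borylation). Borylation of the bulky lithiated 1,3-disubstituted allyl carbamate may be incomplete or not α-selective, or the ate complex may revert before the 1,2-shift. The fallback sets out from 29 and 10 and comes back at 39; the small partner now carries the carbamate and the chain enters in the olefination.
- Stork–Zhao olefination of 29 (Ph3P=CHI, NaHMDS, THF/HMPA, −78 °C) gives (1Z,3R,6R,7S,10R)-1-iodo-3,6,7,10,11-pentamethyldodec-1-ene F8.
- Commercial (R)-but-3-en-2-ol is carbamoylated to (R)-but-3-en-2-yl N,N-diisopropylcarbamate F9.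
- F9 is lithiated (s-BuLi/TMEDA, Et2O, −78 °C) and borylated with 10 to give 2-{(3R)-3-methyl-5-[(1S,3S)-2,2,3-trimethyl-6-methylidenecyclohexyl]pent-1-en-3-yl}-4,4,5,5-tetramethyl-1,3,2-dioxaborolane F10.
- The alkenyllithium from F8 (t-BuLi, −78 °C) is added to F10, and I2 then NaOMe (Zweifel coupling, with Z to E inversion in the anti-elimination) gives 39 directly.

## Further compounds

F1 | step 3 | methyl 2-[(1R,3S)-2,2,3-trimethyl-6-oxocyclohexyl]acetate | COC(=O)C[C@H]1C(=O)CC[C@H](C)C1(C)C
F2 | step 3 | methyl 2-[(1S,3S)-2,2,3-trimethyl-6-methylidenecyclohexyl]acetate | COC(=O)C[C@H]1C(=C)CC[C@H](C)C1(C)C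
F3 | step 3 | 2-[(1S,3S)-2,2,3-trimethyl-6-methylidenecyclohexyl]ethan-1-ol | OCC[C@H]1C(=C)CC[C@H](C)C1(C)C
F4 | step 3 | (1S,3S)-1-(2-iodoethyl)-2,2,3-trimethyl-6-methylidenecyclohexane | ICC[C@H]1C(=C)CC[C@H](C)C1(C)C
F5 | step 16 | (2S,3S,6R)-2,3,6,7-tetramethyloctanal | O=C[C@@H](C)[C@@H](C)CC[C@@H](C)C(C)C
F6 | step 16 | (2R,3Z,5S,6S,9R)-2,5,6,9,10-pentamethylundec-3-en-1-ol | OC[C@H](C)/C=C\[C@@H](C)[C@@H](C)CC[C@@H](C)C(C)C
F7 | step 16 | (2R,5R,6S,9R)-2,5,6,9,10-pentamethylundecan-1-ol | OC[C@H](C)CC[C@@H](C)[C@@H](C)CC[C@@H](C)C(C)C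
F8 | step 21 | (1Z,3R,6R,7S,10R)-1-iodo-3,6,7,10,11-pentamethyldodec-1-ene | I/C=C\[C@H](C)CC[C@@H](C)[C@@H](C)CC[C@@H](C)C(C)C
F9 | step 21 | (R)-but-3-en-2-yl N,N-diisopropylcarbamate | C=C[C@@H](C)OC(=O)N(C(C)C)C(C)C
F10 | step 21 | 2-{(3R)-3-methyl-5-[(1S,3S)-2,2,3-trimethyl-6-methylidenecyclohexyl]pent-1-en-3-yl}-4,4,5,5-tetramethyl-1,3,2-dioxaborolane | C=C[C@@](C)(B1OC(C)(C)C(C)(C)O1)CC[C@H]2C(=C)CC[C@H](C)C2(C)C
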